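The route disconnects the C1–C2 bond of the tetralin (C1 = diarylmethine, C2 = adjacent CH–CH2OH). C1 is doubly benzylic, para to O4′ of the guaiacyl ring and ortho/para to the C8 and C6 methoxy groups of the fused ring, so a C1–O bond ionises easily. C1 is therefore parked as a temporary seven-membered ether to the C3 hydroxymethyl oxygen (a 2-benzoxepine). In the key step a silyl triflate unzips this ether to the quinone-methide-like cation, which an acyclic enol silane of the C2 aldehyde captures: a ring contraction that sets C1 and C2 from the Evans-derived C3 stereocentre.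

Key step: step 9

Remark: tetralin numbering is used for the target (C1 = ArCH, C2 and C3 = the CH–CH2OH carbons, C4 = CH2). Compounds 14–18 are mixtures of epimers at the carbinol/ether carbon that becomes C1, and that centre is drawn without a descriptor. Compounds 1, 5, 6 and 12 are taken as commercial.

Step 1
Reactants: 1 4-(benzyloxy)-3,5-dimethoxybenzaldehyde
Product: 2 4-(benzyloxy)-2-bromo-3,5-dimethoxybenzaldehyde
Conditions: NBS, CHCl3, 60 °C
Reagents that add atoms: N-bromosuccinimide O=C1CCC(=O)N1Br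
Why: Electrophilic aromatic bromination can only occur at the two equivalent free positions, each ortho to one methoxy group and para to the other, so a single monobromide should result.

Step 2
Reactants: 2 4-(benzyloxy)-2-bromo-3,5-dimethoxybenzaldehyde
Product: 3 [4-(benzyloxy)-2-bromo-3,5-dimethoxyphenyl]methanol
Conditions: NaBH4, MeOH/THF, 0 °C
Reagents that add atoms: none
Why: Borohydride reduction of the aldehyde is chemoselective, leaving the aryl bromide and the benzyl ether untouched.

Step 3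
Reactants: 3 [4-(benzyloxy)-2-bromo-3,5-dimethoxyphenyl]methanol
Product: 4 2-(benzyloxy)-4-bromo-5-(bromomethyl)-1,3-dimethoxybenzene
Conditions: PBr3, CH2Cl2, 0 °C
Reagents that add atoms: phosphorus tribromide BrP(Br)Br
Why: The activated benzylic alcohol is converted into the bromide by SN2 displacement of its phosphite ester.

Step 4
Reactants: 5 (4R)-4-benzyl-1,3-oxazolidin-2-one; 6 pent-4-enoyl chloride
Product: 8 (4R)-4-benzyl-3-(pent-4-enoyl)-1,3-oxazolidin-2-one, via N-lithio oxazolidinone 7 (not isolated)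
Conditions: n-BuLi, THF, −78 °C; then 6, −78 → 0 °C
Reagents that add atoms: none
Why: N-Acylation of the lithiated oxazolidinone attaches the Evans auxiliary without touching its stereocentre.

Step 5
Reactants: 8 (4R)-4-benzyl-3-(pent-4-enoyl)-1,3-oxazolidin-2-one; 4 2-(benzyloxy)-4-bromo-5-(bromomethyl)-1,3-dimethoxybenzene
Product: 10 (4R)-4-benzyl-3-[(2S)-2-{[4-(benzyloxy)-2-bromo-3,5-dimethoxyphenyl]methyl}pent-4-enoyl]-1,3-oxazolidin-2-one, via sodium Z-enolate 9 (not isolated)
Conditions: NaHMDS, THF, −78 °C; then 4, −78 → −40 °C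
Reagents that add atoms: none
Why: Evans asymmetric alkylation: the chelated Z-enolate is benzylated on the face opposite the C4 benzyl group of the (R)-auxiliary, which sets the future C3 centre (2S in 10).

Step 6
Reactants: 10 (4R)-4-benzyl-3-[(2S)-2-{[4-(benzyloxy)-2-bromo-3,5-dimethoxyphenyl]methyl}pent-4-enoyl]-1,3-oxazolidin-2-one
Product: 11 (2S)-2-{[4-(benzyloxy)-2-bromo-3,5-dimethoxyphenyl]methyl}pent-4-en-1-ol
Conditions: LiBH4, H2O (1 equiv), Et2O, 0 °C
Reagents that add atoms: none
Why: Reductive cleavage of the imide gives the primary alcohol and returns the auxiliary, without enolisation of the stereocentre and without touching the aryl bromide or the alkene.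

Step 7
Reactants: 11 (2S)-2-{[4-(benzyloxy)-2-bromo-3,5-dimethoxyphenyl]methyl}pent-4-en-1-ol; 12 4-(benzyloxy)-3-methoxybenzaldehyde
Product: 15 (4S)-8-(benzyloxy)-1-[4-(benzyloxy)-3-methoxyphenyl]-7,9-dimethoxy-4-(prop-2-en-1-yl)-1,3,4,5-tetrahydro-2-benzoxepine, via dilithio alkoxide–aryllithium 13 (not isolated), via diol 14 (not isolated)
Conditions: n-BuLi (2.2 equiv), THF, −78 °C; then 12, −78 → 0 °C; aq NH4Cl; crude diol, CSA (5 mol%), 4 Å MS, CH2Cl2 (0.01 M), rt
Reagents that add atoms: none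
Why: Alkoxide formation and Br/Li exchange give an aryllithium that adds 1,2 to the aldehyde, and mild acid then ionises the doubly benzylic carbinol so that the primary alcohol closes the seven-membered ether (SN1 etherification, reversible, favoured by dilution); the new ether centre forms as an epimer mixture, which is irrelevant because it becomes planar in step 9.

Step 8
Reactants: 15 (4S)-8-(benzyloxy)-1-[4-(benzyloxy)-3-methoxyphenyl]-7,9-dimethoxy-4-(prop-2-en-1-yl)-1,3,4,5-tetrahydro-2-benzoxepine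
Product: 17 2-[(4R)-8-(benzyloxy)-1-[4-(benzyloxy)-3-methoxyphenyl]-7,9-dimethoxy-1,3,4,5-tetrahydro-2-benzoxepin-4-yl]acetaldehyde, via vicinal diol 16 (not isolated)
Conditions: OsO4 (2 mol%), NaIO4, 2,6-lutidine, dioxane/H2O 3:1, rt
Reagents that add atoms: osmium tetroxide O=[Os](=O)(=O)=O; sodium periodate [Na+].[O-][I](=O)(=O)=O
Why: Lemieux–Johnson oxidative cleavage of the only alkene, buffered with 2,6-lutidine so that the acid-labile benzylic ether survives; the C4 centre is untouched and no free hydroxyl is present to form a lactol.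

Step 9
Reactants: 17 2-[(4R)-8-(benzyloxy)-1-[4-(benzyloxy)-3-methoxyphenyl]-7,9-dimethoxy-1,3,4,5-tetrahydro-2-benzoxepin-4-yl]acetaldehyde
Product: 21 [(1S,2R,3R)-7-(benzyloxy)-1-[4-(benzyloxy)-3-methoxyphenyl]-6,8-dimethoxy-1,2,3,4-tetrahydronaphthalene-2,3-diyl]dimethanol, via enol silane 18 (not isolated), via benzhydryl cation 19 (not isolated), via silyl-protected aldehyde 20 (not isolated)
Conditions: i-Pr2NEt (1.5 equiv), TMSOTf (1.1 equiv), CH2Cl2, −78 → 0 °C; then TMSOTf (1.3 equiv), −78 → −40 °C; then MeOH, NaBH4, −40 → 0 °C; K2CO3/MeOH work-up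
Reagents that add atoms: none
Why: The aldehyde is first converted into its acyclic TMS enol ether, then more TMSOTf silylates the ring oxygen and ionises the C1–O bond to a benzhydrylium ion stabilised by O4′ (para) and the 8-/6-methoxy groups (ortho/para), which the enol silane captures to form C1–C2; loss of the silyl group gives the aldehyde, which is reduced in the same flask. The closest known reaction type is the Mukaiyama-type SN1 alkylation of enol silanes by Lewis-acid-ionised benzhydryl ethers, here intramolecular, and the overall O→C ring contraction resembles a Petasis–Ferrier rearrangement. The tetralin ring closes in a 6-(enolexo)-exo-trig mode onto the quinone-methide-like C1=C1′ π-bond of the cation. C2 is controlled by C3 through a chair transition state with CH2OSiMe3 equatorial and the enol C=C equatorial and eclipsed by H3 (minimal A1,3 strain), which should give the 2,3-trans relationship. C1 is controlled by the same chair, in which the planar ArCH+ unit is attacked on the face that leaves the guaiacyl ring pseudo-equatorial and anti to the axial H3, which should give 1,2-trans/1,3-cis, and both ether epimers of 17 converge on the one cation. The step needs C- over O-capture and an acyclic rather than a cyclic enol: re-closure through oxygen is reversible while C–C formation is not, and the temporary ether keeps O9 away from the aldehyde so that no lactol-derived cyclic enol ether (which would lead to the 2,3-cis isomer) can form.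

Step 10
Reactants: 21 [(1S,2R,3R)-7-(benzyloxy)-1-[4-(benzyloxy)-3-methoxyphenyl]-6,8-dimethoxy-1,2,3,4-tetrahydronaphthalene-2,3-diyl]dimethanol
Product: 22 (+)-8-methoxyisolariciresinol
Conditions: H2 (1 atm), 10% Pd/C, MeOH/EtOAc, rt
Reagents that add atoms: none
Why: Catalytic hydrogenolysis cleaves both aryl benzyl ethers, while the diarylmethine C–C bonds, the methyl ethers and the three stereocentres are inert, and no new stereocentre is formed.

Compound list
1 | 4-(benzyloxy)-3,5-dimethoxybenzaldehyde | COc1cc(C=O)cc(OC)c1OCc1ccccc1 | starting material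
2 | 4-(benzyloxy)-2-bromo-3,5-dimethoxybenzaldehyde | COc1cc(C=O)c(Br)c(OC)c1OCc1ccccc1 | intermediate
3 | [4-(benzyloxy)-2-bromo-3,5-dimethoxyphenyl]methanol | COc1cc(CO)c(Br)c(OC)c1OCc1ccccc1 | intermediate
4 | 2-(benzyloxy)-4-bromo-5-(bromomethyl)-1,3-dimethoxybenzene | COc1cc(CBr)c(Br)c(OC)c1OCc1ccccc1 | intermediate
5 | (4R)-4-benzyl-1,3-oxazolidin-2-one | O=C1N[C@H](Cc2ccccc2)CO1 | starting material
6 | pent-4-enoyl chloride | C=CCCC(=O)Cl | starting material
7 | N-lithio derivative of 5 | [Li]N1[C@H](Cc2ccccc2)COC1=O | intermediate (not isolated)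
8 | (4R)-4-benzyl-3-(pent-4-enoyl)-1,3-oxazolidin-2-one | C=CCCC(=O)N1[C@H](Cc2ccccc2)COC1=O | intermediate
9 | sodium (Z)-enolate of 8 | C=CC/C=C(\O[Na])N1[C@H](Cc2ccccc2)COC1=O | intermediate (not isolated)
10 | (4R)-4-benzyl-3-[(2S)-2-{[4-(benzyloxy)-2-bromo-3,5-dimethoxyphenyl]methyl}pent-4-enoyl]-1,3-oxazolidin-2-one | C=CC[C@@H](Cc1cc(OC)c(OCc2ccccc2)c(OC)c1Br)C(=O)N1[C@H](Cc2ccccc2)COC1=O | intermediate
11 | (2S)-2-{[4-(benzyloxy)-2-bromo-3,5-dimethoxyphenyl]methyl}pent-4-en-1-ol | C=CC[C@H](CO)Cc1cc(OC)c(OCc2ccccc2)c(OC)c1Br | intermediate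
12 | 4-(benzyloxy)-3-methoxybenzaldehyde | COc1cc(C=O)ccc1OCc1ccccc1 | starting material
13 | dilithio species of 11 (lithium alkoxide, aryllithium in place of Br) | C=CC[C@H](CO[Li])Cc1cc(OC)c(OCc2ccccc2)c(OC)c1[Li] | intermediate (not isolated)
14 | (2S)-2-({4-(benzyloxy)-2-[[4-(benzyloxy)-3-methoxyphenyl](hydroxy)methyl]-3,5-dimethoxyphenyl}methyl)pent-4-en-1-ol, carbinol epimers | C=CC[C@H](CO)Cc1cc(OC)c(OCc2ccccc2)c(OC)c1C(O)c1ccc(OCc2ccccc2)c(OC)c1 | intermediate (not isolated)
15 | (4S)-8-(benzyloxy)-1-[4-(benzyloxy)-3-methoxyphenyl]-7,9-dimethoxy-4-(prop-2-en-1-yl)-1,3,4,5-tetrahydro-2-benzoxepine, C1 epimers | C=CC[C@@H]1COC(c2ccc(OCc3ccccc3)c(OC)c2)c2c(OC)c(OCc3ccccc3)c(OC)cc2C1 | intermediate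
16 | 3-[(4R)-8-(benzyloxy)-1-[4-(benzyloxy)-3-methoxyphenyl]-7,9-dimethoxy-1,3,4,5-tetrahydro-2-benzoxepin-4-yl]propane-1,2-diol, epimer mixture | OCC(O)C[C@@H]1COC(c2ccc(OCc3ccccc3)c(OC)c2)c2c(OC)c(OCc3ccccc3)c(OC)cc2C1 | intermediate (not isolated)
17 | 2-[(4R)-8-(benzyloxy)-1-[4-(benzyloxy)-3-methoxyphenyl]-7,9-dimethoxy-1,3,4,5-tetrahydro-2-benzoxepin-4-yl]acetaldehyde, C1 epimers | O=CC[C@@H]1COC(c2ccc(OCc3ccccc3)c(OC)c2)c2c(OC)c(OCc3ccccc3)c(OC)cc2C1 | intermediate
18 | trimethylsilyl enol ether of 17 (E/Z), (4R)-4-[2-(trimethylsilyloxy)ethenyl] benzoxepine | C[Si](C)(C)OC=C[C@@H]1COC(c2ccc(OCc3ccccc3)c(OC)c2)c2c(OC)c(OCc3ccccc3)c(OC)cc2C1 | intermediate (not isolated)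
19 | [4-(benzyloxy)-3-methoxyphenyl]{3-(benzyloxy)-2,4-dimethoxy-6-[(2R)-4-(trimethylsilyloxy)-2-[(trimethylsilyloxy)methyl]but-3-en-1-yl]phenyl}methylium triflate | C[Si](C)(C)OC=C[C@H](CO[Si](C)(C)C)Cc1cc(OC)c(OCc2ccccc2)c(OC)c1[CH+]c1ccc(OCc2ccccc2)c(OC)c1.[O-]S(=O)(=O)C(F)(F)F | intermediate (not isolated)
20 | (1S,2R,3R)-7-(benzyloxy)-1-[4-(benzyloxy)-3-methoxyphenyl]-6,8-dimethoxy-3-[(trimethylsilyloxy)methyl]-1,2,3,4-tetrahydronaphthalene-2-carbaldehyde | COc1cc([C@H]2c3c(cc(OC)c(OCc4ccccc4)c3OC)C[C@@H](CO[Si](C)(C)C)[C@@H]2C=O)ccc1OCc1ccccc1 | intermediate (not isolated)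
21 | [(1S,2R,3R)-7-(benzyloxy)-1-[4-(benzyloxy)-3-methoxyphenyl]-6,8-dimethoxy-1,2,3,4-tetrahydronaphthalene-2,3-diyl]dimethanol | COc1cc([C@H]2c3c(cc(OC)c(OCc4ccccc4)c3OC)C[C@@H](CO)[C@@H]2CO)ccc1OCc1ccccc1 | intermediate
22 | (+)-8-methoxyisolariciresinol, (1S,2R,3R)-1-(4-hydroxy-3-methoxyphenyl)-2,3-bis(hydroxymethyl)-6,8-dimethoxy-1,2,3,4-tetrahydronaphthalen-7-ol | COc1cc([C@H]2c3c(cc(OC)c(O)c3OC)C[C@@H](CO)[C@@H]2CO)ccc1O | target

Total step count: 10. Longest linear sequence: 9 steps (1 → 22 through steps 1–3 and 5–10).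

Steps most likely to fail

Step 9. The cationic C1 may be attacked on both faces, because the peri 8-methoxy group disfavours the pseudo-equatorial guaiacyl ring on which the 1,3-induction from C3 relies, and the open transition state may also leak to the C2 epimer. The fallback sets out from 17 and comes back at 21; it replaces the substrate-controlled enol silane by an auxiliary-controlled chlorotitanium enolate. Pinnick oxidation of 17 (NaClO2, NaH2PO4, 2-methyl-2-butene) should give 2-[(4R)-8-(benzyloxy)-1-[4-(benzyloxy)-3-methoxyphenyl]-7,9-dimethoxy-1,3,4,5-tetrahydro-2-benzoxepin-4-yl]acetic acid F1. Activation as the pivalic mixed anhydride and reaction with 5 (Et3N, LiCl, THF) should give the N-acyl oxazolidinone F2. With TiCl4/i-Pr2NEt in CH2Cl2 at −78 °C the chelated Z-enolate forms while further TiCl4 opens the benzoxepine. The cation should then be captured on the enolate face opposite the auxiliary benzyl group, the same sense as in step 5, so the (R)-auxiliary delivers 2R and gives the cyclised hydroxy imide F3. LiBH4 reduction of the imide in F3 then gives 21.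

Step 7. Intermolecular etherification to oligomers may outrun the entropically slower seven-membered ring closure, and the hindered di-ortho-substituted aryllithium may be lost by proton transfer before it adds. The fallback sets out from 11 and comes back at 22; it gives up the temporary ring for a permanent benzyl ether. NaH/BnBr should convert 11 into the benzyl ether F4. Br/Li exchange (t-BuLi, THF, −78 °C) and addition to 12 should give the benzhydrol F5. Lemieux–Johnson cleavage should give the hydroxy aldehyde F6, which cannot form a lactol because O9 is benzylated. The TMSOTf/i-Pr2NEt closure of step 9, now silylating and ionising the free carbinol, with the same NaBH4 quench, should give the tribenzyl alcohol F7. Hydrogenolysis of its three benzyl ethers (H2, Pd/C) gives 22.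

Step 8. Periodate and osmium may attack the electron-rich rings or over-oxidise the aldehyde, and the aqueous medium may open the benzylic ether. The fallback sets out from 15 and comes back at 17; it separates the two oxidations so that the substrate never meets aqueous periodate. Upjohn dihydroxylation (OsO4 cat., NMO, acetone/H2O) with isolation of diol 16 is followed by anhydrous glycol fission with Pb(OAc)4/K2CO3 in CH2Cl2 at 0 °C (Criegee oxidation) to 17.

Further compounds
F1 | step 9 | 2-[(4R)-8-(benzyloxy)-1-[4-(benzyloxy)-3-methoxyphenyl]-7,9-dimethoxy-1,3,4,5-tetrahydro-2-benzoxepin-4-yl]acetic acid | OC(=O)C[C@@H]1COC(c2ccc(OCc3ccccc3)c(OC)c2)c2c(OC)c(OCc3ccccc3)c(OC)cc2C1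
F2 | step 9 | (4R)-4-benzyl-3-{2-[(4R)-8-(benzyloxy)-1-[4-(benzyloxy)-3-methoxyphenyl]-7,9-dimethoxy-1,3,4,5-tetrahydro-2-benzoxepin-4-yl]acetyl}-1,3-oxazolidin-2-one | O=C(C[C@@H]1COC(c2ccc(OCc3ccccc3)c(OC)c2)c2c(OC)c(OCc3ccccc3)c(OC)cc2C1)N1[C@H](Cc2ccccc2)COC1=O
F3 | step 9 | (4R)-4-benzyl-3-{[(1S,2R,3R)-7-(benzyloxy)-1-[4-(benzyloxy)-3-methoxyphenyl]-3-(hydroxymethyl)-6,8-dimethoxy-1,2,3,4-tetrahydronaphthalen-2-yl]carbonyl}-1,3-oxazolidin-2-one | COc1cc([C@H]2c3c(cc(OC)c(OCc4ccccc4)c3OC)C[C@@H](CO)[C@@H]2C(=O)N2[C@H](Cc3ccccc3)COC2=O)ccc1OCc1ccccc1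
F4 | step 7 | 2-(benzyloxy)-5-[(2S)-2-[(benzyloxy)methyl]pent-4-en-1-yl]-4-bromo-1,3-dimethoxybenzene | C=CC[C@H](COCc1ccccc1)Cc1cc(OC)c(OCc2ccccc2)c(OC)c1Br
F5 | step 7 | {3-(benzyloxy)-6-[(2S)-2-[(benzyloxy)methyl]pent-4-en-1-yl]-2,4-dimethoxyphenyl}[4-(benzyloxy)-3-methoxyphenyl]methanol, carbinol epimers | C=CC[C@H](COCc1ccccc1)Cc1cc(OC)c(OCc2ccccc2)c(OC)c1C(O)c1ccc(OCc2ccccc2)c(OC)c1
F6 | step 7 | (3R)-4-(benzyloxy)-3-({4-(benzyloxy)-2-[[4-(benzyloxy)-3-methoxyphenyl](hydroxy)methyl]-3,5-dimethoxyphenyl}methyl)butanal, carbinol epimers | O=CC[C@H](COCc1ccccc1)Cc1cc(OC)c(OCc2ccccc2)c(OC)c1C(O)c1ccc(OCc2ccccc2)c(OC)c1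
F7 | step 7 | {(1S,2R,3R)-7-(benzyloxy)-1-[4-(benzyloxy)-3-methoxyphenyl]-3-[(benzyloxy)methyl]-6,8-dimethoxy-1,2,3,4-tetrahydronaphthalen-2-yl}methanol | COc1cc([C@H]2c3c(cc(OC)c(OCc4ccccc4)c3OC)C[C@@H](COCc3ccccc3)[C@@H]2CO)ccc1OCc1ccccc1
F0 | step 8 | none | none
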